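## Retrosynthetic overview

1. Enabling feature (cembrane locants: C1 ring-fusion CH, C2 O–CH, C16 lactone C=O, C19 the acetoxymethyl carbon on C8): in the 14-membered carbocycle C9 and C10 are both allylic CH2 groups, so C9–C10 is the central σ-bond of the ring 1,5-diene C7=C8–C9–C10–C11=C12 and can be made by joining two allyl units at their unsubstituted ends.
2. Last ring: C9–C10 of the 14-membered ring, by nickel-catalysed electroreductive allyl–allyl coupling of a C10 allylic bromide with a C7 allylic carbonate kept in its unrearranged 2-methylene form (C8=C9H2); the same event creates the C7=C8 olefin.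
3. First ring: C1–C2 and the lactone O–C16 bond, by enantioselective allylboration/lactonization of enal 13 with allylboronate 9; this sets C1 and C2 and forms the cis α-methylene-γ-butyrolactone.
4. Hidden repeat: both partners come from one Baylis–Hillman adduct (7) of a C7 aldehyde cut out of geraniol, once as the boronate (C10–C14, C1, C15–C17) and once as the reduced 2-methylene-1,3-diol (C2–C9, C19).
5. Order of ring formation: lactone ring (step 11), then the 14-membered carbocycle (step 14).

Key step: step 14

Remark 1: locants are those the atoms carry in the target, also in open-chain intermediates.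
Remark 2: 7 is racemic; its carbinol carbon becomes C1 (sp2 in 9) or C7 (carried as an epimer mixture, sp2 after step 14), so the SMILES leave this centre undefined and no resolution is needed.
Remark 3: (R)-TRIP is (R)-3,3′-bis(2,4,6-triisopropylphenyl)-1,1′-binaphthyl-2,2′-diyl hydrogen phosphate; the R enantiomer is assigned on the assumption that it directs the allyl group to the Re face of the aldehyde as with simple aldehydes, and the S enantiomer is used if the sense proves opposite with 9.

## Route

Step 1
Reactants: 1 geraniol
Product: 2 geranyl tert-butyldimethylsilyl ether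
Conditions: TBSCl, imidazole, CH2Cl2, 0 °C to rt
Reagents that add atoms: tert-butyldimethylsilyl chloride, CC(C)(C)[Si](C)(C)Cl
Why: Silylation of a primary allylic alcohol (silyl ether formation); the group should survive steps 2–12 and is exchanged for bromide in one neutral operation in step 13.

Step 2
Reactants: 2 geranyl tert-butyldimethylsilyl ether
Product: 3 terminal epoxide of 2 (racemic)
Conditions: mCPBA (1.05 equiv), CH2Cl2, −20 to 0 °C
Reagents that add atoms: 3-chloroperbenzoic acid, OOC(=O)c1cccc(Cl)c1
Why: Prilezhaev epoxidation, which should prefer the remote isopropylidene olefin because the olefin next to the silyloxy group is inductively deactivated; the epoxide centre is racemic and is removed in step 3.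

Step 3
Reactants: 3 terminal epoxide of 2
Product: 5 (4E)-6-(tert-butyldimethylsilyloxy)-4-methylhex-4-enal, via glycol 4 (not isolated)
Conditions: H5IO6, THF/H2O, 0 °C
Reagents that add atoms: none
Why: Periodic acid opens the epoxide to glycol 4 and cleaves it in the same flask (Malaprade glycol cleavage) with loss of acetone; the aldehyde oxygen is the former epoxide oxygen and the E olefin is untouched.

Step 4
Reactants: 5 (4E)-6-(tert-butyldimethylsilyloxy)-4-methylhex-4-enal; 6 methyl acrylate
Product: 7 methyl (6E)-8-(tert-butyldimethylsilyloxy)-3-hydroxy-6-methyl-2-methylideneoct-6-enoate (racemic)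
Conditions: DABCO (1 equiv), neat in 6 (5 equiv), rt, 5 d
Reagents that add atoms: none
Why: Morita–Baylis–Hillman reaction of an unhindered aliphatic aldehyde with an acrylate; the new carbinol centre is racemic and irrelevant (Remark 2).

Step 5
Reactants: 7 Baylis–Hillman adduct
Product: 8 methyl (6E)-3-acetoxy-8-(tert-butyldimethylsilyloxy)-6-methyl-2-methylideneoct-6-enoate
Conditions: Ac2O, pyridine, DMAP (cat.), CH2Cl2, 0 °C
Reagents that add atoms: acetic anhydride, CC(=O)OC(C)=O
Why: Acetylation turns the hydroxyl into the leaving group needed for the SN2′ borylation of step 6.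

Step 6
Reactants: 8 Baylis–Hillman acetate
Product: 9 methyl (2E,6E)-8-(tert-butyldimethylsilyloxy)-6-methyl-2-[(pinacolatoboryl)methyl]octa-2,6-dienoate
Conditions: B2pin2 (1.1 equiv), CuCl (10 mol %), LiCl, KOAc, DMF, rt
Reagents that add atoms: bis(pinacolato)diboron, CC1(C)OB(OC1(C)C)B1OC(C)(C)C(C)(C)O1
Why: Copper-catalysed borylation of a Baylis–Hillman acetate (conjugate borylation then β-acetoxy elimination, overall SN2′) should give the 2E isomer with the C14 chain cis to CH2B, as is general for SN2′ substitution of acrylate-derived Baylis–Hillman acetates; the silyl ether and the trisubstituted olefin are inert.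

Step 7
Reactants: 7 Baylis–Hillman adduct
Product: 10 (6E)-8-(tert-butyldimethylsilyloxy)-6-methyl-2-methylideneoct-6-ene-1,3-diol
Conditions: iBu2AlH (3.3 equiv), CH2Cl2, −78 to 0 °C; aq. potassium sodium tartrate
Reagents that add atoms: none
Why: 1,2-Reduction of the acrylate ester by iBu2AlH at low temperature (ester reduction) should give the 2-methylene-1,3-diol; silyl ether and olefins are inert.

Step 8
Reactants: 10 2-methylene-1,3-diol
Product: 11 (6E)-8-(tert-butyldimethylsilyloxy)-3-hydroxy-6-methyl-2-methylideneoct-6-en-1-yl acetate
Conditions: AcCl (1.05 equiv), 2,4,6-collidine, CH2Cl2, −78 °C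
Reagents that add atoms: acetyl chloride, CC(Cl)=O
Why: Site-selective acylation, since at −78 °C with a hindered pyridine base the primary allylic hydroxyl (C19) should be acetylated much faster than the secondary one (C7).

Step 9
Reactants: 11 monoacetate
Product: 12 (6E)-3,8-dihydroxy-6-methyl-2-methylideneoct-6-en-1-yl acetate
Conditions: HF·pyridine, pyridine, THF, 0 °C
Reagents that add atoms: none
Why: Fluoride-mediated desilylation under buffered conditions, which should leave the acetate in place and not promote acyl migration.

Step 10
Reactants: 12 diol acetate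
Product: 13 (6E)-3-hydroxy-6-methyl-2-methylidene-8-oxooct-6-en-1-yl acetate
Conditions: TEMPO (10 mol %), PhI(OAc)2, CH2Cl2, rt
Reagents that add atoms: none
Why: Oxoammonium (TEMPO) oxidation is selective for primary over secondary alcohols, so only C2 should be oxidized, and the conjugated E enal forms without isomerization.

Step 11
Reactants: 9 allylboronate; 13 hydroxy enal
Product: 15 hydroxy lactone (1S,2S; cis; C7–OH; C19–OAc; C10–OTBS), via pinacol borate 14 (not isolated)
Conditions: (R)-TRIP (10 mol %), 4 Å molecular sieves, toluene, rt; then PPTS (10 mol %), 40 °C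
Reagents that add atoms: none
Why: Chiral-phosphoric-acid-catalysed allylboration through a closed six-membered chair followed by lactonization: the C14 chain, cis to CH2B in 9, sits axial and gives the syn adduct 14 (hence the cis lactone), the catalyst directs the allyl group to the Re face of the aldehyde so that C2 and with it C1 become S, and the borate oxygen then displaces methoxide from the ester to close the lactone ring.

Step 12
Reactants: 15 hydroxy lactone
Product: 16 carbonate lactone (C7–OCO2Me)
Conditions: ClCO2Me, pyridine, DMAP (cat.), CH2Cl2, 0 °C
Reagents that add atoms: methyl chloroformate, COC(Cl)=O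
Why: Acylation of the remaining secondary allylic hydroxyl with a chloroformate (carbonate formation) installs a leaving group for oxidative addition that is inert in step 13.

Step 13
Reactants: 16 carbonate lactone
Product: 17 bromo carbonate lactone (C10–Br)
Conditions: Ph3PBr2 (1.3 equiv), CH2Cl2, 0 °C to rt
Reagents that add atoms: dibromotriphenylphosphorane, BrP(Br)(c1ccccc1)(c1ccccc1)c1ccccc1
Why: Ph3PBr2 converts a primary silyl ether directly into the bromide (silyloxyphosphonium formation, then SN2 by bromide) without liberating HBr, which matters for the acid-sensitive allylic C2–O bond of the lactone; carbonate and acetate are spectators.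

Step 14
Reactants: 17 bromo carbonate lactone
Product: 19 CNP0158848.2 [(1S,2S,3E,7Z,11E)-19-acetoxycembra-3,7,11,15(17)-tetraen-16,2-olide], via nickelacycle 18 (not isolated)
Conditions: NiBr2(bpy) (20 mol %; bpy = 2,2′-bipyridine), Bu4NBr, DMF, divided cell, carbon-felt cathode, Zn anode, constant current, 17 added by syringe pump over 10 h (final ≤ 2 mM), 2.1 F/mol, rt
Reagents that add atoms: none
Why: Proposed new method: zerovalent nickel–bipyridine formed at the cathode adds oxidatively to the C10–Br bond and, after one-electron reduction, to the allylic carbonate (loss of CO2 and methoxide), so that both allyl units end on one nickel centre (18), which couples them by reductive elimination at their unsubstituted CH2 termini C9 and C10; the closest known reaction types are the stoichiometric zerovalent-nickel cyclization of α,ω-bis(allylic bromides) to 12- to 18-membered 1,5-dienes and the intermolecular nickel–bipyridine-catalysed electroreductive coupling of allylic halides and esters, merged here into a catalytic ring closure. The 14-membered carbocycle is closed by head-to-head (1,1′) C(sp3)–C(sp3) reductive elimination within a 15-membered nickelacycle. No stereocentre is formed: the racemic carbonate carbon C7 becomes sp2, the geometry of the new C7=C8 olefin is set by the preference of the C6 chain for the syn position of the 1,2-disubstituted η3-allyl (cis to the acetoxymethyl branch, trans to C9, which is 7Z by the sequence rule), and C11=C12 should keep its E geometry because syn/anti exchange would need nickel σ-bound at the fully substituted C12. The step needs 1,1′ coupling over 1,3′ and 3,3′ coupling (secured by the two unsubstituted termini and by the lower strain of the 14-membered ring against the 12- and 10-membered alternatives), ring closure over oligomerization (secured by feeding 17 at the rate at which charge is passed), and reaction at C–Br and C–OCO2Me only (secured by their faster oxidative addition compared with the C19 acetate and the allylic C2–O bond of the lactone, and by stopping at the two electrons per molecule that the coupling consumes).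

## Compound list

1 | geraniol, (2E)-3,7-dimethylocta-2,6-dien-1-ol | CC(C)=CCC/C(C)=C/CO | starting material
2 | geranyl tert-butyldimethylsilyl ether | CC(C)=CCC/C(C)=C/CO[Si](C)(C)C(C)(C)C | intermediate
3 | terminal (isopropylidene) epoxide of 2, racemic | CC1(C)OC1CC/C(C)=C/CO[Si](C)(C)C(C)(C)C | intermediate
4 | glycol from 3, racemic (not isolated) | CC(C)(O)C(O)CC/C(C)=C/CO[Si](C)(C)C(C)(C)C | intermediate
5 | (4E)-6-(tert-butyldimethylsilyloxy)-4-methylhex-4-enal | O=CCC/C(C)=C/CO[Si](C)(C)C(C)(C)C | intermediate
6 | methyl acrylate | C=CC(=O)OC | starting material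
7 | methyl (6E)-8-(tert-butyldimethylsilyloxy)-3-hydroxy-6-methyl-2-methylideneoct-6-enoate, racemic | C=C(C(=O)OC)C(O)CC/C(C)=C/CO[Si](C)(C)C(C)(C)C | intermediate
8 | methyl (6E)-3-acetoxy-8-(tert-butyldimethylsilyloxy)-6-methyl-2-methylideneoct-6-enoate | C=C(C(=O)OC)C(OC(C)=O)CC/C(C)=C/CO[Si](C)(C)C(C)(C)C | intermediate
9 | methyl (2E,6E)-8-(tert-butyldimethylsilyloxy)-6-methyl-2-[(4,4,5,5-tetramethyl-1,3,2-dioxaborolan-2-yl)methyl]octa-2,6-dienoate | COC(=O)/C(CB1OC(C)(C)C(C)(C)O1)=C/CC/C(C)=C/CO[Si](C)(C)C(C)(C)C | intermediate
10 | (6E)-8-(tert-butyldimethylsilyloxy)-6-methyl-2-methylideneoct-6-ene-1,3-diol | C=C(CO)C(O)CC/C(C)=C/CO[Si](C)(C)C(C)(C)C | intermediate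
11 | (6E)-8-(tert-butyldimethylsilyloxy)-3-hydroxy-6-methyl-2-methylideneoct-6-en-1-yl acetate | C=C(COC(C)=O)C(O)CC/C(C)=C/CO[Si](C)(C)C(C)(C)C | intermediate
12 | (6E)-3,8-dihydroxy-6-methyl-2-methylideneoct-6-en-1-yl acetate | C=C(COC(C)=O)C(O)CC/C(C)=C/CO | intermediate
13 | (6E)-3-hydroxy-6-methyl-2-methylidene-8-oxooct-6-en-1-yl acetate | C=C(COC(C)=O)C(O)CC/C(C)=C/C=O | intermediate
14 | open-chain syn (1S,2S) adduct of 9 and 13 as its O-pinacolboryl ether, methyl ester (not isolated; C7 epimers) | C=C(C(=O)OC)[C@H](CC/C(C)=C/CO[Si](C)(C)C(C)(C)C)[C@H](/C=C(\C)CCC(O)C(=C)COC(C)=O)OB1OC(C)(C)C(C)(C)O1 | intermediate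
15 | (4S,5S)-5-[(1E)-7-acetoxy-5-hydroxy-2-methyl-6-methylidenehept-1-en-1-yl]-4-[(3E)-5-(tert-butyldimethylsilyloxy)-3-methylpent-3-en-1-yl]-3-methylideneoxolan-2-one (C7 epimers) | C=C1C(=O)O[C@@H](/C=C(\C)CCC(O)C(=C)COC(C)=O)[C@H]1CC/C(C)=C/CO[Si](C)(C)C(C)(C)C | intermediate
16 | C7 methyl carbonate of 15 (C7 epimers) | C=C1C(=O)O[C@@H](/C=C(\C)CCC(OC(=O)OC)C(=C)COC(C)=O)[C@H]1CC/C(C)=C/CO[Si](C)(C)C(C)(C)C | intermediate
17 | (4S,5S)-5-[(1E)-7-acetoxy-5-(methoxycarbonyloxy)-2-methyl-6-methylidenehept-1-en-1-yl]-4-[(3E)-5-bromo-3-methylpent-3-en-1-yl]-3-methylideneoxolan-2-one (C7 epimers) | C=C1C(=O)O[C@@H](/C=C(\C)CCC(OC(=O)OC)C(=C)COC(C)=O)[C@H]1CC/C(C)=C/CBr | intermediate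
18 | bis(allyl)(2,2′-bipyridine)nickel metallacycle, drawn in its σ,σ form: 19 with divalent nickel between C9 and C10 (not isolated) | C=C1C(=O)O[C@H]2/C=C(\C)CC/C=C(\COC(C)=O)C[Ni-2]3([n+]4ccccc4-c4cccc[n+]34)C/C=C(\C)CC[C@@H]12 | intermediate
19 | CNP0158848.2, (1S,2S,3E,7Z,11E)-19-acetoxycembra-3,7,11,15(17)-tetraen-16,2-olide (cis-fused lactone) | C=C1C(=O)O[C@H]2/C=C(\C)CC/C=C(\COC(C)=O)CC/C=C(\C)CC[C@@H]12 | target

## Step count and risks

Total steps: 14. Longest linear sequence: 12 steps (1–4, then 7–14).

Steps most likely to fail:

1. Step 14 (carries the label). What may go wrong: intermolecular coupling to oligomers outpacing ring closure; partial loss of the C11=C12 geometry through syn/anti exchange of the allylnickel unit; coupling at a substituted terminus to 12-membered rings; β-hydride loss from the C7–C9 allyl unit to a diene; slow reductive consumption of the C19 acetate of 19 once 17 is used up. Fallback (known chemistry, a stoichiometric reagent and a different precursor in place of catalysis and the cell): it sets out from 15. Ph3PBr2 (2.4 equiv) with 2,6-lutidine in CH2Cl2 should turn both the silyl ether and the C7 hydroxyl into allylic bromides and give bis(allylic bromide) F1. F1 is drawn as the transposed primary bromide; its C7=C8 isomers and any secondary bromide are equivalent, because all give the same allylnickel unit. F1 is then added slowly to excess Ni(CO)4 in N-methylpyrrolidone at 50 °C. This is the stoichiometric zerovalent-nickel cyclization of α,ω-bis(allylic bromides), established for 12- to 18-membered 1,5-dienes and for ester-containing chains, and it leaves acetates and lactones alone. The route is rejoined at 19.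

2. Step 11. What may go wrong: insufficient facial discrimination by the catalyst with the ester-substituted, weakly nucleophilic boronate; a competing open transition state that erodes the syn (cis) selectivity; acid-promoted ionization of the allylic C2–O bond during lactonization, with epimerization at C2. Fallback (resolution in place of asymmetric catalysis): it sets out from 9 and 13. These are heated without any catalyst (toluene, 100 °C); the closed chair alone fixes the cis relationship and the borate lactonizes thermally without acid. This should give 15 together with its mirror-image lactone F3, through borate 14 and mirror-image borate F2. 15 is separated from F3 by preparative chromatography on a chiral stationary phase, and the route is rejoined at 15.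

3. Step 13. What may go wrong: bromide-induced allylic transposition to the tertiary bromide; attack of adventitious HBr on the allylic C2–O bond of the lactone or on the trisubstituted olefins; decomposition of the allylic bromide on purification. Fallback (no halide at all): it sets out from 16. HF·pyridine removes the silyl group to give allylic alcohol F4. ClCO2Me and pyridine convert it into bis(methyl carbonate) F5. F5 is cyclized under the conditions of step 14, both oxidative additions then taking place at allylic carbonates. The route is rejoined at 19.

## Further compounds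

F1 | step 14 | bis(allylic bromide): 17 with bromide in place of the carbonate, drawn as the transposed primary C9 bromide (C7=C8 geometry undefined) | C=C1C(=O)O[C@@H](/C=C(\C)CCC=C(CBr)COC(C)=O)[C@H]1CC/C(C)=C/CBr
F2 | step 11 | mirror-image (1R,2R) borate, enantiomer of 14 | C=C(C(=O)OC)[C@@H](CC/C(C)=C/CO[Si](C)(C)C(C)(C)C)[C@@H](/C=C(\C)CCC(O)C(=C)COC(C)=O)OB1OC(C)(C)C(C)(C)O1
F3 | step 11 | mirror-image (4R,5R) lactone, enantiomer of 15 | C=C1C(=O)O[C@H](/C=C(\C)CCC(O)C(=C)COC(C)=O)[C@@H]1CC/C(C)=C/CO[Si](C)(C)C(C)(C)C
F4 | step 13 | allylic alcohol: 16 with C10–OH in place of the silyl ether | C=C1C(=O)O[C@@H](/C=C(\C)CCC(OC(=O)OC)C(=C)COC(C)=O)[C@H]1CC/C(C)=C/CO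
F5 | step 13 | bis(methyl carbonate): F4 with C10–OCO2Me | C=C1C(=O)O[C@@H](/C=C(\C)CCC(OC(=O)OC)C(=C)COC(C)=O)[C@H]1CC/C(C)=C/COC(=O)OC
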